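## Retrosynthetic overview

1. Target ⇐ Shiina lactonisation of the C12 tertiary alcohol onto the C17 acrylic acid. The acid carbon is the isopropenyl CH3 of (R)-limonene, carried as a TBDPS-protected allylic alcohol.
2. The C11/C12 diol and the 14-membered carbocycle ⇐ syn-dihydroxylation of an E-Δ11,12 alkene ⇐ ring-closing metathesis of a C11 vinyl group and a C12 isopropenyl group.
3. The THF ring (C4–O–C7) ⇐ epoxidation of the E-Δ3,4 alkene followed by 5-exo epoxy-alcohol closure by the C7 hydroxyl. The C7 carbinol comes from a vinyl-Grignard addition to aldehyde 7.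
4. Key step: an Eschenmoser–Claisen-type [3,3] rearrangement (ethyl vinyl ether Claisen) of the allylic alcohol made from limononaldehyde-type keto-aldehyde 4 (isopropenylMgBr, then ketone methylenation). It forms the C5–C6 bond and the E-C3=C4 alkene.
5. C1 (R) comes from (R)-limonene oxide. Ring order: THF, then the 14-membered carbocycle (RCM), then the seven-membered lactone last.

Numbering is cembrane numbering: C1 is the CH bearing C15, C12 is the lactone carbinol carbon, and C17 is the acid carbon.

Assumptions (one line each):
- (R)-Limonene oxide is bought as the cis/trans mixture, and the epoxide stereocentres are erased in Step 3.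
- SeO2/TBHP oxidises only the isopropenyl CH3 of 1, and the epoxide survives.
- The ring-closing metathesis gives the E-Δ11,12 alkene.
- Facial selectivity in Steps 9 and 12 comes only from the existing stereocentres and is modest, so the wrong diastereomers are removed by chromatography at the acetate stages (12 and 15).

## Route

**Step 1**
Reactants: 1, (R)-limonene 1,2-oxide (cis/trans mixture, C4 = R)
Product: 2, limonene oxide with the isopropenyl CH3 oxidised to CH2OH
Conditions: SeO2 (10 mol %), TBHP (5.5 M in decane), CH2Cl2, 0→25 °C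
Reagents that add atoms: tert-butyl hydroperoxide, CC(C)(C)OO (oxygen source)
Why: SeO2 allylic oxidation (ene reaction, then [2,3]-shift of the allylseleninic acid) occurs at the isopropenyl CH3, which is favoured over the tertiary ring C–H. The C1 stereocentre is untouched.

**Step 2**
Reactants: 2
Product: 3, TBDPS ether of 2
Conditions: TBDPSCl, imidazole, DMF, 25 °C
Reagents that add atoms: TBDPSCl, CC(C)(C)[Si](Cl)(c1ccccc1)c1ccccc1
Why: The hindered silyl ether survives the later Grignard, Wittig, Claisen and acid steps and is a placeholder for C17.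

**Step 3**
Reactants: 3, TBDPS ether of 2
Product: 4, (3R)-3-[3-(TBDPSO)prop-1-en-2-yl]-6-oxoheptanal
Conditions: H5IO6 (1.5 equiv), THF/Et2O, 0→25 °C
Reagents that add atoms: periodic acid, O=I(O)(O)(O)(O)O
Why: Periodic acid opens the epoxide to the 1,2-diol in situ and cleaves it (Malaprade) to the methyl ketone and the aldehyde. Periodate supplies the one net oxygen atom (water is consumed and regenerated). C1 is unchanged and the epoxide configurations are erased.

**Step 4**
Reactants: 4
Product: 5, (5R)-5-[3-(TBDPSO)prop-1-en-2-yl]-7-hydroxy-8-methylnon-8-en-2-one (C7 epimeric mixture, which is C3 in cembrane numbering)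
Conditions: isopropenylMgBr (1.2 equiv), THF, −78 °C
Reagents that add atoms: isopropenylmagnesium bromide, C=C(C)[Mg]Br
Why: Grignard addition at −78 °C is chemoselective for the aldehyde over the methyl ketone. The new carbinol stereocentre is destroyed in the Claisen step, so its configuration does not matter.

**Step 5**
Reactants: 5
Product: 6, (5R)-5-[3-(TBDPSO)prop-1-en-2-yl]-2,8-dimethylnona-1,8-dien-3-ol (C3 epimeric mixture, C12 isopropenyl installed)
Conditions: Ph3P+CH3 Br− (3 equiv), KOtBu (3 equiv), THF, 0→25 °C
Reagents that add atoms: methylenetriphenylphosphorane, C=P(c1ccccc1)(c1ccccc1)c1ccccc1 (adds CH2)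
Why: Wittig methylenation of the methyl ketone gives the C12 isopropenyl group needed for RCM. It is done now so that no ketone or acetate is present in the later Grignard and RCM steps, and the excess ylide tolerates the free allylic alkoxide.

**Step 6 (key step)**
Reactants: 6
Product: 7, (4E,7R)-7-[3-(TBDPSO)prop-1-en-2-yl]-4,10-dimethylundeca-4,10-dienal
Conditions: (i) CH2=CHOEt (excess), Hg(OAc)2 (cat.), 25 °C; (ii) toluene, Et3N, 180 °C, sealed tube
Reagents that add atoms: ethyl vinyl ether, C=COCC (net +C2H2; EtOH is lost)
Why: Mercury-catalysed vinyl-ether exchange gives the allyl vinyl ether, and the Claisen [3,3] rearrangement through a chair transition state forms the C5–C6 bond. It places the aldehyde at C7 and sets the E-trisubstituted C3=C4 alkene, so both C3 epimers converge on one product.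

**Step 7 (parallel branch)**
Reactants: 8, 2,3-dibromoprop-1-ene
Product: 9, 2-bromohexa-1,5-diene
Conditions: allylMgBr, CuI (cat.), THF, −30→0 °C
Reagents that add atoms: allylmagnesium bromide, C=CC[Mg]Br
Why: Cu-catalysed SN2 coupling at the allylic bromide leaves the vinyl bromide intact. This gives the C8–C11 unit with a terminal vinyl group for RCM.

**Step 8**
Reactants: 7, 9 (converted in situ to its vinyl Grignard)
Product: 10, C7 allylic alcohol (C7 epimeric mixture; E-Δ3,4, C8 exo-methylene, C11 vinyl, C12 isopropenyl)
Conditions: 9, Mg, THF, 25 °C; then anhydrous CeCl3, then 7, −78 °C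
Reagents that add atoms: none
Why: The organocerium reagent adds 1,2 to the aldehyde and suppresses enolisation. C7 forms as a roughly 1:1 epimeric mixture, and the epimers are resolved after THF formation.

**Step 9**
Reactants: 10
Product: 11, THF alcohol (carried isomer 1R,3S,4R,7S, separated in Step 10)
Conditions: (i) mCPBA (0.95 equiv), NaHCO3, CH2Cl2, −20 °C; (ii) CSA (0.1 equiv), 25 °C
Reagents that add atoms: mCPBA, O=C(OO)c1cccc(Cl)c1 (net +O)
Why: The trisubstituted E-Δ3,4 alkene is by far the most peracid-reactive alkene and gives a trans-epoxide. Acid-promoted 5-exo opening at the tertiary C4 by the C7 hydroxyl proceeds with inversion, which converts the E geometry into the anti (3S,4R) relationship, and C7 is carried over from 10.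

**Step 10**
Reactants: 11
Product: 12, C3 acetate of 11 (single diastereomer after chromatography)
Conditions: Ac2O, pyridine, DMAP, CH2Cl2, 25 °C
Reagents that add atoms: acetic anhydride, CC(=O)OC(C)=O
Why: O-acetylation installs the final C3-OAc. The acetates are more easily separated than the alcohols, so the (1R,3S,4R,7S) isomer is isolated here.

**Step 11**
Reactants: 12
Product: 13, 14-membered E-Δ11,12 macrocycle
Conditions: Hoveyda–Grubbs II (10 mol %), toluene, 2 mM, 80 °C
Reagents that add atoms: none (ethylene is lost)
Why: Ring-closing metathesis joins the C11 vinyl group to the C12 isopropenyl group. It forms the trisubstituted alkene and closes the carbocycle at high dilution, and the E geometry is favoured in the macrocycle.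

**Step 12**
Reactants: 13
Product: 14, (11R,12R)-diol
Conditions: OsO4 (cat.), NMO, acetone/H2O, 0 °C
Reagents that add atoms: N-methylmorpholine N-oxide, C[N+]1([O-])CCOCC1 (oxygen source, +2 OH)
Why: Upjohn syn-dihydroxylation attacks the most electron-rich alkene, and syn addition to an E-alkene gives the like (R,R)/(S,S) pair. The macrocycle conformation selects the face, and any (S,S) diastereomer is removed at Step 13.

**Step 13**
Reactants: 14
Product: 15, C11 acetate with free C12 tertiary alcohol
Conditions: Ac2O, pyridine, DMAP (cat.), CH2Cl2, 0 °C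
Reagents that add atoms: acetic anhydride, CC(=O)OC(C)=O
Why: The secondary C11–OH is acetylated selectively, the tertiary C12–OH is inert under these mild conditions, and the mono-acetates of the two diol diastereomers are separable.

**Step 14**
Reactants: 15
Product: 16, primary allylic alcohol (C17–OH)
Conditions: TBAF, AcOH (1:1), THF, 0 °C
Reagents that add atoms: none
Why: Buffered fluoride removes the TBDPS group without cleaving or migrating the acetates.

**Step 15**
Reactants: 16
Product: 17, α-methylene aldehyde
Conditions: Dess–Martin periodinane, NaHCO3, CH2Cl2, 0 °C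
Reagents that add atoms: none
Why: A mild, non-acidic oxidation of the primary allylic alcohol leaves the tertiary alcohol, the acetates and the alkenes untouched.

**Step 16**
Reactants: 17
Product: 18, α-methylene carboxylic acid
Conditions: NaClO2, NaH2PO4, 2-methyl-2-butene, tBuOH/H2O, 25 °C
Reagents that add atoms: sodium chlorite, [Na+].[O-]Cl=O (+O)
Why: Pinnick oxidation is chemoselective for the aldehyde, and the alkene scavenger protects the alkenes from HOCl.

**Step 17**
Reactants: 18
Product: 19, Granosolide B
Conditions: MNBA, DMAP, Et3N, toluene, 2 mM, syringe pump, 25→80 °C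
Reagents that add atoms: none (H2O is lost)
Why: Shiina lactonisation through the mixed anhydride closes the seven-membered lactone onto the tertiary C12 alcohol in the preorganised macrocycle. C12 is not epimerised because no bond to it is broken.

## Compound list
1 | (R)-limonene 1,2-oxide (cis/trans mixture) | CC(=C)[C@@H]1CCC2(C)OC2C1 | starting material
2 | (4R)-4-(3-hydroxyprop-1-en-2-yl)-1-methyl-7-oxabicyclo[4.1.0]heptane | OCC(=C)[C@@H]1CCC2(C)OC2C1 | intermediate
3 | TBDPS ether of 2 | CC(C)(C)[Si](c1ccccc1)(c1ccccc1)OCC(=C)[C@@H]1CCC2(C)OC2C1 | intermediate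
4 | (3R)-3-[3-(TBDPSO)prop-1-en-2-yl]-6-oxoheptanal | CC(=O)CC[C@@H](C(=C)CO[Si](c1ccccc1)(c1ccccc1)C(C)(C)C)CC=O | intermediate
5 | (5R)-5-[3-(TBDPSO)prop-1-en-2-yl]-7-hydroxy-8-methylnon-8-en-2-one (C3 epimers) | CC(=O)CC[C@@H](C(=C)CO[Si](c1ccccc1)(c1ccccc1)C(C)(C)C)CC(O)C(C)=C | intermediate
6 | (5R)-5-[3-(TBDPSO)prop-1-en-2-yl]-2,8-dimethylnona-1,8-dien-3-ol (C3 epimers) | C=C(C)CC[C@@H](C(=C)CO[Si](c1ccccc1)(c1ccccc1)C(C)(C)C)CC(O)C(C)=C | intermediate
7 | (4E,7R)-7-[3-(TBDPSO)prop-1-en-2-yl]-4,10-dimethylundeca-4,10-dienal | C=C(C)CC[C@@H](C(=C)CO[Si](c1ccccc1)(c1ccccc1)C(C)(C)C)C/C=C(/CCC=O)C | intermediate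
8 | 2,3-dibromoprop-1-ene | C=C(Br)CBr | starting material
9 | 2-bromohexa-1,5-diene | C=C(Br)CCC=C | intermediate
10 | C7 allylic alcohol (C7 epimers; E-Δ3,4, C8 exo-methylene, C11 vinyl, C12 isopropenyl) | C=C(C)CC[C@@H](C(=C)CO[Si](c1ccccc1)(c1ccccc1)C(C)(C)C)C/C=C(/CCC(O)C(=C)CCC=C)C | intermediate
11 | THF alcohol (1R,3S,4R,7S isomer) | C=C(C)CC[C@@H](C(=C)CO[Si](c1ccccc1)(c1ccccc1)C(C)(C)C)C[C@H](O)[C@@]1(C)CC[C@H](O1)C(=C)CCC=C | intermediate
12 | C3 acetate of 11 | C=C(C)CC[C@@H](C(=C)CO[Si](c1ccccc1)(c1ccccc1)C(C)(C)C)C[C@H](OC(C)=O)[C@@]1(C)CC[C@H](O1)C(=C)CCC=C | intermediate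
13 | 14-membered E-Δ11,12 macrocycle | C=C(CO[Si](c1ccccc1)(c1ccccc1)C(C)(C)C)[C@@H]1CC/C(C)=C/CCC(=C)[C@@H]2CC[C@@](C)(O2)[C@@H](OC(C)=O)C1 | intermediate
14 | (11R,12R)-diol | C=C(CO[Si](c1ccccc1)(c1ccccc1)C(C)(C)C)[C@@H]1CC[C@@](C)(O)[C@H](O)CCC(=C)[C@@H]2CC[C@@](C)(O2)[C@@H](OC(C)=O)C1 | intermediate
15 | C11 acetate, C12 free OH | C=C(CO[Si](c1ccccc1)(c1ccccc1)C(C)(C)C)[C@@H]1CC[C@@](C)(O)[C@H](OC(C)=O)CCC(=C)[C@@H]2CC[C@@](C)(O2)[C@@H](OC(C)=O)C1 | intermediate
16 | C17 primary allylic alcohol | C=C(CO)[C@@H]1CC[C@@](C)(O)[C@H](OC(C)=O)CCC(=C)[C@@H]2CC[C@@](C)(O2)[C@@H](OC(C)=O)C1 | intermediate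
17 | α-methylene aldehyde | C=C(C=O)[C@@H]1CC[C@@](C)(O)[C@H](OC(C)=O)CCC(=C)[C@@H]2CC[C@@](C)(O2)[C@@H](OC(C)=O)C1 | intermediate
18 | α-methylene carboxylic acid | C=C(C(=O)O)[C@@H]1CC[C@@](C)(O)[C@H](OC(C)=O)CCC(=C)[C@@H]2CC[C@@](C)(O2)[C@@H](OC(C)=O)C1 | intermediate
19 | Granosolide B | C=C1C(=O)O[C@]2(C)CC[C@@H]1C[C@H](OC(C)=O)[C@@]1(C)CC[C@H](O1)C(=C)CC[C@H]2OC(C)=O | target

## Step count
Total steps: 17. Longest linear sequence: 16 steps (1 → 2 → 3 → 4 → 5 → 6 → 7 → 10 → 11 → 12 → 13 → 14 → 15 → 16 → 17 → 18 → 19, via Steps 1–6 and 8–17). Step 7 is a parallel branch.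

## Three steps most likely to fail
1. **Step 9 (epoxidation/THF closure).** The epoxide face is controlled only weakly by the remote C1 centre and C7 is epimeric, so the desired (3S,4R,7S) isomer may be a minor component of four diastereomers.
   Fallback: convert aldehyde 7 to its dimethyl acetal, because mCPBA would oxidise the free aldehyde. Epoxidise the Δ3,4 alkene and separate the two trans-epoxides, which differ only relative to C1. Hydrolyse the acetal, add the C8–C11 organocerium reagent, and cyclise with CSA. The two C7 epimers are then the only mixture, and they are separated after acetylation.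
2. **Step 11 (macro-RCM).** The C15 isopropenyl-derived alkene can compete for ring closure (12- versus 14-membered), and the E/Z outcome is uncertain.
   Fallback: omit Step 5 so the C12 methyl ketone is kept, and use the Grignard from 2-bromo-5,5-dimethoxypent-1-ene in place of 9 in Step 8. After THF formation and acetylation, hydrolyse the acetal and close the ring by intramolecular SmI2 pinacol cross-coupling of the C11 aldehyde onto the C12 ketone. This makes the C11–C12 diol directly and replaces Steps 11 and 12.
3. **Step 12 (OsO4).** OsO4 may attack the 1,1-disubstituted alkenes or the wrong face of the macrocycle, giving the (11S,12S) diol.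
   Fallback: carry alkene 13 through TBDPS removal, oxidation and Pinnick oxidation to the macrocyclic acid. Epoxidise the trisubstituted Δ11,12 alkene with mCPBA, and let the C17 acid open the tertiary epoxide at C12 (7-exo, inversion, CSA) to give the hydroxy-lactone. Then invert C11 by Mitsunobu reaction with AcOH, which also installs the C11 acetate and gives the (11R,12R) pattern.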